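**Retrosynthetic overview**

1. The C50 polyene is cut at C11=C12 and C11'=C12' (double Wittig): C10 trienedial 18 plus two molecules of C20 phosphonium salt 17.
2. 17 comes from vinyl carbinol 16, and 16 from the 2-substituted β-ionone 14. The ring (C1–C6 bond) is closed by acid cyclisation of the acyclic dienone 13. Both identical rings are made this way at the monomer stage, before the polyene exists; no ring is formed later.
3. 13 comes from methyl ketone 7 by ethynylation and a Saucy–Marbet C3 extension.
4. Key disconnection: the terminal allylic C–O bond of the side chain (together with its E-trisubstituted alkene) is made from the secondary allylic alcohol 5 by a [3,3] oxygen transposition with acyl trapping; 5 comes from keto-aldehyde 3 and 2-bromopropene.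
5. 3 comes from (+)-limonene 1,2-oxide 1 by glycol cleavage; C4 of limonene becomes C2 and C2' (both R).

Assumption: the target is all-E (2R,2'R)-2,2'-bis[(E)-4-hydroxy-3-methylbut-2-enyl]-β,β-carotene (carotenoid numbering used throughout), and commercial (+)-limonene 1,2-oxide (cis/trans mixture, 4R) is enantiomerically pure at C4.

**Route**

Step 1
Reactants: 1 (+)-limonene 1,2-oxide
Product: 3 (3R)-6-oxo-3-(prop-1-en-2-yl)heptanal, via limonene glycol 2 (not isolated)
Conditions: H5IO6 (1.2 equiv), THF/H2O, 0 °C to rt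
Reagents that add atoms: water, O
Why: Aqueous periodic acid hydrates the epoxide to the glycol and cleaves it at once (Malaprade glycol cleavage), so both epoxide diastereomers converge on one keto-aldehyde while the (4R) methine of limonene, the future C2 of each ring, is not touched.

Step 2
Reactants: 3 (3R)-6-oxo-3-(prop-1-en-2-yl)heptanal; 4 2-bromopropene
Product: 5 (5R)-7-hydroxy-8-methyl-5-(prop-1-en-2-yl)non-8-en-2-one (C7 epimer mixture)
Conditions: CrCl2 (4 equiv), NiCl2 (2 mol%), DMF, rt
Reagents that add atoms: none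
Why: The Nozaki–Hiyama–Kishi reaction adds the isopropenylchromium species (trivalent chromium) to the aldehyde only, leaving the methyl ketone and the stereocentre intact; the new carbinol centre is an inconsequential epimer mixture because step 3 erases it.

Step 3
Reactants: 5 (5R)-7-hydroxy-8-methyl-5-(prop-1-en-2-yl)non-8-en-2-one
Product: 7 (2E,5R)-2-methyl-8-oxo-5-(prop-1-en-2-yl)non-2-en-1-yl pivalate, via primary allylic alcohol 6 (not isolated)
Conditions: O3ReOSiPh3 (3 mol%), pivalic anhydride (Piv2O, 1.3 equiv, slow addition), 2,6-di-tert-butyl-4-methylpyridine (5 mol%), Et2O, −40 to 0 °C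
Reagents that add atoms: pivalic anhydride, CC(C)(C)C(=O)OC(=O)C(C)(C)C
Why: Proposed new method: acyl-funnelled oxo-rhenium 1,3-transposition, in which the perrhenate ester of 5 (heptavalent rhenium) undergoes the usual chair [3,3] oxygen shift (C6 chain equatorial, hence E) to the primary perrhenate, and only this unhindered primary centre is pivaloylated by Piv2O (through a transient pivaloyl perrhenate that returns the ReO3 unit), so the terminal C–O bond of the target is formed and the secondary/primary equilibrium and the E/Z ratio are locked kinetically, because the hindered secondary carbinol is acylated far more slowly and a pivalate cannot re-enter the [3,3] manifold; the closest known reaction types are the O3ReOSiPh3-catalysed 1,3-transposition of allylic alcohols with silylative trapping of the primary isomer and oxo-metal-catalysed acyl transfer from anhydrides, and no stereocentre is created or touched.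

Step 4
Reactants: 7 (2E,5R)-2-methyl-8-oxo-5-(prop-1-en-2-yl)non-2-en-1-yl pivalate; 8 ethynylmagnesium bromide
Product: 9 (2E,5R)-8-hydroxy-2,8-dimethyl-5-(prop-1-en-2-yl)dec-2-en-9-yn-1-yl pivalate (C8 epimer mixture)
Conditions: HC≡CMgBr (1.5 equiv), THF, −20 to 0 °C; NH4Cl aq
Reagents that add atoms: none
Why: Grignard 1,2-addition of the weakly nucleophilic ethynyl reagent to the methyl ketone is much faster than attack on the hindered pivalate at low temperature, and the new tertiary carbinol centre (epimer mixture) is destroyed in step 5.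

Step 5
Reactants: 9 (2E,5R)-8-hydroxy-2,8-dimethyl-5-(prop-1-en-2-yl)dec-2-en-9-yn-1-yl pivalate; 10 2-methoxypropene
Product: 13 (2E,5R,10E)-2,8-dimethyl-12-oxo-5-(prop-1-en-2-yl)trideca-2,8,10-trien-1-yl pivalate (8E/8Z mixture), via propargyl isopropenyl ether 11 (not isolated), via allenyl ketone 12 (not isolated)
Conditions: 2-methoxypropene (4 equiv), TsOH·H2O (0.5 mol%), toluene, 90 °C (sealed); then NaOH (cat.), MeOH, 0 °C
Reagents that add atoms: none
Why: Saucy–Marbet reaction, in which acid-catalysed ketal exchange gives the propargyl isopropenyl ether, its propargyl Claisen [3,3] shift gives the β-allenyl ketone, and base isomerises this to the conjugated dienone, adding the C3 unit of the ionone side chain without touching the stereocentre or the pivalate.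

Step 6
Reactants: 13 (2E,5R,10E)-2,8-dimethyl-12-oxo-5-(prop-1-en-2-yl)trideca-2,8,10-trien-1-yl pivalate
Product: 14 (2E)-2-methyl-4-{(1R)-2,2,4-trimethyl-3-[(1E)-3-oxobut-1-en-1-yl]cyclohex-3-en-1-yl}but-2-en-1-yl pivalate (the 2-substituted β-ionone)
Conditions: 96% H2SO4 (5 equiv), CH2Cl2, −20 to −5 °C, 10 min; ice
Reagents that add atoms: none
Why: Classical Brønsted-acid cation–olefin cyclisation of the pseudoionone type, in which Markovnikov protonation of the isopropenyl group gives the tertiary cation that is captured 6-endo by the C8=C9 alkene to close the C1–C6 ring bond and the strong acid funnels the product to the conjugated β-isomer; the stereocentre is retained (not formed) because ring closure should outrun 1,2-hydride shift, as in cyclisations of 2-methyl homologues of the irone series, and the side-chain alkene is deactivated by its allylic acyloxy group and cannot reach the cation through a six-membered transition state.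

Step 7
Reactants: 14 the 2-substituted β-ionone; 15 vinylmagnesium bromide
Product: 16 (2E)-4-{(1R)-3-[(1E)-3-hydroxy-3-methylpenta-1,4-dien-1-yl]-2,2,4-trimethylcyclohex-3-en-1-yl}-2-methylbut-2-en-1-yl pivalate (carbinol epimer mixture)
Conditions: CH2=CHMgBr (1.3 equiv), THF, −30 to 0 °C; NH4Cl aq
Reagents that add atoms: none
Why: Grignard 1,2-addition of vinylmagnesium bromide to the enone carbonyl (the standard vinyl-β-ionol synthesis) proceeds at low temperature without touching the pivalate, and the carbinol epimers converge in step 8.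

Step 8
Reactants: 16 the vinyl carbinol
Product: 17 {(2E,4E)-3-methyl-5-[(5R)-2,6,6-trimethyl-5-[(2E)-3-methyl-4-(pivaloyloxy)but-2-en-1-yl]cyclohex-1-en-1-yl]penta-2,4-dien-1-yl}triphenylphosphonium bromide
Conditions: PPh3·HBr (1.05 equiv), MeOH, 0 °C to rt; crystallise
Reagents that add atoms: triphenylphosphine hydrobromide, Br.c1ccc(cc1)P(c1ccccc1)c1ccccc1
Why: Acid ionises the tertiary doubly allylic alcohol to a pentadienyl cation that PPh3 captures at the unhindered terminus (SN1' phosphonium salt formation, as for the C15 Wittig salt of carotenoid manufacture), giving mainly the (2E,4E) salt, whereas the primary allylic pivalate is not ionised by this weak acid.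

Step 9
Reactants: 17 the C20 phosphonium bromide (two molecules); 18 (2E,4E,6E)-2,7-dimethylocta-2,4,6-trienedial
Product: 20 (2R,2'R)-2,2'-bis[(E)-4-hydroxy-3-methylbut-2-enyl]-β,β-carotene, via bis-pivalate 19 (not isolated)
Conditions: NaOMe (2.5 equiv), MeOH/CH2Cl2, 0 °C to rt; then NaOMe (excess), MeOH/THF, 55 °C; then n-heptane, 90 °C
Reagents that add atoms: none
Why: Two-fold Wittig olefination of the semi-stabilised allylic ylide with the C10 dialdehyde builds C11=C12 and C11'=C12' (C20 + C10 + C20 carotenoid assembly), methoxide then removes both pivalates by transesterification, and heating equilibrates (11Z) isomers to the all-E polyene while C2 and C2' are remote and unaffected.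

**Compound list**

1 | (+)-limonene 1,2-oxide, (4R)-1-methyl-4-(prop-1-en-2-yl)-7-oxabicyclo[4.1.0]heptane, cis/trans mixture | CC12OC1C[C@@H](CC2)C(C)=C | starting material
2 | limonene glycol, (4R)-1-methyl-4-(prop-1-en-2-yl)cyclohexane-1,2-diol | CC1(O)C(O)C[C@@H](CC1)C(C)=C | intermediate (not isolated)
3 | (3R)-6-oxo-3-(prop-1-en-2-yl)heptanal | O=CC[C@@H](CCC(C)=O)C(C)=C | intermediate
4 | 2-bromopropene | CC(Br)=C | starting material
5 | (5R)-7-hydroxy-8-methyl-5-(prop-1-en-2-yl)non-8-en-2-one, C7 epimers | CC(=C)C(O)C[C@@H](CCC(C)=O)C(C)=C | intermediate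
6 | (5R,7E)-9-hydroxy-8-methyl-5-(prop-1-en-2-yl)non-7-en-2-one | CC(=O)CC[C@H](C/C=C(\C)CO)C(C)=C | intermediate (not isolated)
7 | (2E,5R)-2-methyl-8-oxo-5-(prop-1-en-2-yl)non-2-en-1-yl pivalate | CC(=O)CC[C@H](C/C=C(\C)COC(=O)C(C)(C)C)C(C)=C | intermediate
8 | ethynylmagnesium bromide | C#C[Mg]Br | starting material
9 | (2E,5R)-8-hydroxy-2,8-dimethyl-5-(prop-1-en-2-yl)dec-2-en-9-yn-1-yl pivalate, C8 epimers | C#CC(C)(O)CC[C@H](C/C=C(\C)COC(=O)C(C)(C)C)C(C)=C | intermediate
10 | 2-methoxypropene | COC(C)=C | starting material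
11 | (2E,5R)-2,8-dimethyl-5-(prop-1-en-2-yl)-8-(prop-1-en-2-yloxy)dec-2-en-9-yn-1-yl pivalate | C#CC(C)(OC(C)=C)CC[C@H](C/C=C(\C)COC(=O)C(C)(C)C)C(C)=C | intermediate (not isolated)
12 | (2E,5R)-2,8-dimethyl-12-oxo-5-(prop-1-en-2-yl)trideca-2,8,9-trien-1-yl pivalate (allenyl ketone) | CC(=O)CC=C=C(C)CC[C@H](C/C=C(\C)COC(=O)C(C)(C)C)C(C)=C | intermediate (not isolated)
13 | (2E,5R,10E)-2,8-dimethyl-12-oxo-5-(prop-1-en-2-yl)trideca-2,8,10-trien-1-yl pivalate, 8E/8Z mixture | CC(=O)/C=C/C=C(C)CC[C@H](C/C=C(\C)COC(=O)C(C)(C)C)C(C)=C | intermediate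
14 | (2E)-2-methyl-4-{(1R)-2,2,4-trimethyl-3-[(1E)-3-oxobut-1-en-1-yl]cyclohex-3-en-1-yl}but-2-en-1-yl pivalate | CC(=O)/C=C/C1=C(C)CC[C@H](C/C=C(\C)COC(=O)C(C)(C)C)C1(C)C | intermediate
15 | vinylmagnesium bromide | C=C[Mg]Br | starting material
16 | (2E)-4-{(1R)-3-[(1E)-3-hydroxy-3-methylpenta-1,4-dien-1-yl]-2,2,4-trimethylcyclohex-3-en-1-yl}-2-methylbut-2-en-1-yl pivalate, carbinol epimers | C=CC(C)(O)/C=C/C1=C(C)CC[C@H](C/C=C(\C)COC(=O)C(C)(C)C)C1(C)C | intermediate
17 | {(2E,4E)-3-methyl-5-[(5R)-2,6,6-trimethyl-5-[(2E)-3-methyl-4-(pivaloyloxy)but-2-en-1-yl]cyclohex-1-en-1-yl]penta-2,4-dien-1-yl}triphenylphosphonium bromide | [Br-].C(/C=C(\C)/C=C/C1=C(C)CC[C@H](C/C=C(\C)COC(=O)C(C)(C)C)C1(C)C)[P+](c2ccccc2)(c3ccccc3)c4ccccc4 | intermediate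
18 | (2E,4E,6E)-2,7-dimethylocta-2,4,6-trienedial | O=C/C(C)=C/C=C/C=C(C)/C=O | starting material
19 | (2R,2'R)-2,2'-bis[(E)-3-methyl-4-(pivaloyloxy)but-2-enyl]-β,β-carotene | CC1=C(/C=C/C(C)=C/C=C/C(C)=C/C=C/C=C(C)/C=C/C=C(C)/C=C/C2=C(C)CC[C@H](C/C=C(\C)COC(=O)C(C)(C)C)C2(C)C)C(C)(C)[C@@H](C/C=C(\C)COC(=O)C(C)(C)C)CC1 | intermediate (not isolated)
20 | (2R,2'R)-2,2'-bis[(E)-4-hydroxy-3-methylbut-2-enyl]-β,β-carotene | CC1=C(/C=C/C(C)=C/C=C/C(C)=C/C=C/C=C(C)/C=C/C=C(C)/C=C/C2=C(C)CC[C@H](C/C=C(\C)CO)C2(C)C)C(C)(C)[C@@H](C/C=C(\C)CO)CC1 | target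

**Step count and risks**

Total step count: 9. Longest linear sequence: 9 steps (1 to 20; step 9 joins two molecules of 17 with commercial 18).

The three steps most likely to fail:

Step 3 (the proposed new reaction). Risks are that the anhydride or the pivalic acid formed slows the perrhenate catalyst, that 5 is acylated before it rearranges, or that slow trapping lets the E/Z ratio drift. The fallback uses only known chemistry and replaces the acyl funnel by a silyl relay in three separate operations. It sets out from 5: O3ReOSiPh3 (2 mol%) with N,O-bis(trimethylsilyl)acetamide in Et2O at 0 °C (the established silylative trap of the primary isomer) gives (5R,7E)-8-methyl-5-(prop-1-en-2-yl)-9-(trimethylsilyloxy)non-7-en-2-one F1. K2CO3 in MeOH then releases alcohol 6, now isolated, and PivCl/pyridine/DMAP in CH2Cl2 gives the pivalate, so the route is rejoined at 7.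

Step 6 (ring closure). Risks are erosion of the stereocentre by 1,2-hydride shift or deprotonation next to the tertiary cation, and acid damage to the allylic pivalate. The fallback changes the initiation from protonation to hydrogen-atom transfer. It sets out from 13: Co(salen) (C16H14CoN2O2, divalent cobalt, 5 mol%), N-fluoro-2,4,6-trimethylpyridinium triflate and PhSiH3 in hexafluoroisopropanol at 0 °C deliver a hydrogen atom only to the 1,1-disubstituted isopropenyl group. The tertiary radical is oxidised and closes onto the dienone (radical–polar crossover cyclisation) without a long-lived free cation, giving mainly the non-conjugated α-isomer (2E)-2-methyl-4-{(1R)-2,2,4-trimethyl-3-[(1E)-3-oxobut-1-en-1-yl]cyclohex-4-en-1-yl}but-2-en-1-yl pivalate F2. A brief treatment of F2 with cold 96% H2SO4 (the classical α-to-β ionone isomerisation, in which no cation arises next to the stereocentre) moves the double bond into conjugation and rejoins the route at 14.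

Step 9 (double Wittig with in-flask pivalate removal). Risks are incomplete methanolysis of the hindered esters on the poorly soluble C60 intermediate and low yields of the two-fold olefination. The fallback reverses the polarity of the coupling and removes the ester before the polyene is built. It sets out from 14 (and from 18 for the C10 partner):
- Horner–Wadsworth–Emmons reaction of 14 with diethyl (cyanomethyl)phosphonate/NaH in THF gives (2E,4E)-3-methyl-5-{(5R)-2,6,6-trimethyl-5-[(2E)-3-methyl-4-(pivaloyloxy)but-2-en-1-yl]cyclohex-1-en-1-yl}penta-2,4-dienenitrile F3 (the 2Z isomer is removed).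
- Excess iBu2AlH in toluene at −78 °C with acidic work-up reduces the nitrile to the aldehyde and cleaves the pivalate in the same operation, giving (2E,4E)-5-{(5R)-5-[(2E)-4-hydroxy-3-methylbut-2-en-1-yl]-2,6,6-trimethylcyclohex-1-en-1-yl}-3-methylpenta-2,4-dienal F4.
- Dialdehyde 18 is reduced with NaBH4 to (2E,4E,6E)-2,7-dimethylocta-2,4,6-triene-1,8-diol F5, which with PPh3·HBr in MeOH gives (2E,4E,6E)-2,7-dimethylocta-2,4,6-triene-1,8-diylbis(triphenylphosphonium) dibromide F6.
- Double Wittig reaction of F6 with two equivalents of F4 (NaOMe, MeOH/CH2Cl2, then heating in n-heptane) gives the free diol directly and comes back to the route at 20.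

Further compounds
F1 | step 3 | (5R,7E)-8-methyl-5-(prop-1-en-2-yl)-9-(trimethylsilyloxy)non-7-en-2-one | CC(=O)CC[C@H](C/C=C(\C)CO[Si](C)(C)C)C(C)=C
F2 | step 6 | (2E)-2-methyl-4-{(1R)-2,2,4-trimethyl-3-[(1E)-3-oxobut-1-en-1-yl]cyclohex-4-en-1-yl}but-2-en-1-yl pivalate, C3 epimers | CC(=O)/C=C/C1C(C)=CC[C@H](C/C=C(\C)COC(=O)C(C)(C)C)C1(C)C
F3 | step 9 | (2E,4E)-3-methyl-5-{(5R)-2,6,6-trimethyl-5-[(2E)-3-methyl-4-(pivaloyloxy)but-2-en-1-yl]cyclohex-1-en-1-yl}penta-2,4-dienenitrile | N#C/C=C(\C)/C=C/C1=C(C)CC[C@H](C/C=C(\C)COC(=O)C(C)(C)C)C1(C)C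
F4 | step 9 | (2E,4E)-5-{(5R)-5-[(2E)-4-hydroxy-3-methylbut-2-en-1-yl]-2,6,6-trimethylcyclohex-1-en-1-yl}-3-methylpenta-2,4-dienal | O=C/C=C(\C)/C=C/C1=C(C)CC[C@H](C/C=C(\C)CO)C1(C)C
F5 | step 9 | (2E,4E,6E)-2,7-dimethylocta-2,4,6-triene-1,8-diol | OC/C(C)=C/C=C/C=C(C)/CO
F6 | step 9 | (2E,4E,6E)-2,7-dimethylocta-2,4,6-triene-1,8-diylbis(triphenylphosphonium) dibromide | [Br-].[Br-].C(/C(C)=C/C=C/C=C(C)/C[P+](c1ccccc1)(c1ccccc1)c1ccccc1)[P+](c1ccccc1)(c1ccccc1)c1ccccc1
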